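**Plan**

- Retrosynthesis: the C3–O bond is traced back to a C3–B bond. Ring C is then cut at O1–C2 and C3–C4 together, giving an o-hydroxybenzyl alcohol of ring A and an (E)-4-hydroxystyrylboronate. Ring A is cut at C8–prenyl and C4a–C4 back to 5-methoxyresorcinol, and the boronate at the aryl–vinyl bond back to 4-iodophenol and vinylboronate.
- Enabling feature: O1–C8a–C4a–C4 of ring A is a latent o-quinone methide, C2=C3 is the double bond of a 4-hydroxystyrene, and boron on C3 stands in for the 3-hydroxyl.
- Forward: ring A is dressed by two directed lithiations (prenyl at C8, formyl at C4a), deprotected, silylated at O7 and reduced. The boronate is made by Heck coupling. Ring C closes in the [4+2] addition, then C–B oxidation and desilylation finish the route.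
- Stereochemistry: the 2,3-trans relation comes from the E alkene under suprafacial addition and from stereoretentive C–B oxidation. The absolute configuration (2R,3S) comes from the chiral phosphoric acid.

Key step: step 8

Assumption: the absolute sense of induction of the phosphoric acid in step 8 cannot be derived with certainty for this new pairing; the acid is used as the enantiomer that delivers the drawn configuration of 15, to be assigned from the first run.

**Route**

Step 1
Reactants: 1 5-methoxyresorcinol
Product: 2 1-methoxy-3,5-bis(methoxymethoxy)benzene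
Conditions: MOMCl (2.5 equiv), i-Pr2NEt (3 equiv), CH2Cl2, 0 °C → rt
Reagents that add atoms: chloromethyl methyl ether, COCCl
Why: Williamson-type O-alkylation of both phenols (MOM protection) installs the two strong directing groups needed for the lithiations that follow; no stereocentre is formed.

Step 2
Reactants: 2 1-methoxy-3,5-bis(methoxymethoxy)benzene; 3 prenyl bromide (1-bromo-3-methylbut-2-ene)
Product: 5 5-methoxy-1,3-bis(methoxymethoxy)-2-(3-methylbut-2-en-1-yl)benzene, via aryllithium 4 (not isolated)
Conditions: n-BuLi (1.1 equiv), THF, 0 °C; then CuI (10 mol %), 3, −78 °C → rt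
Reagents that add atoms: none
Why: Directed ortho-metalation removes the proton flanked by both OMOM groups (the most acidic, doubly coordinated site), and copper-catalysed SN2 allylation of the aryllithium with prenyl bromide fixes the prenyl group at the future C8.

Step 3
Reactants: 5 5-methoxy-1,3-bis(methoxymethoxy)-2-(3-methylbut-2-en-1-yl)benzene
Product: 7 6-methoxy-2,4-bis(methoxymethoxy)-3-(3-methylbut-2-en-1-yl)benzaldehyde, via aryllithium 6 (not isolated)
Conditions: n-BuLi (1.2 equiv), TMEDA, THF, −20 → 0 °C; then DMF, −78 °C → rt; H2O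
Reagents that add atoms: N,N-dimethylformamide, CN(C)C=O
Why: A second directed ortho-metalation at one of the two equivalent positions between OMOM and OMe, followed by formylation of the aryllithium with DMF (Bouveault-type), places the future C4 carbon on the future C4a.

Step 4
Reactants: 7 6-methoxy-2,4-bis(methoxymethoxy)-3-(3-methylbut-2-en-1-yl)benzaldehyde
Product: 8 2,4-dihydroxy-6-methoxy-3-(3-methylbut-2-en-1-yl)benzaldehyde
Conditions: 3 M aq. HCl, MeOH, rt
Reagents that add atoms: none
Why: Acid-catalysed transacetalisation cleaves both MOM ethers, and the formyl group lowers the nucleophilicity of both phenols (one of them hydrogen-bonded to it), so addition of OH to the prenyl alkene should stay slow at rt, as in the deprotection of related prenylated 2,4-dihydroxyaryl carbonyl compounds.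

Step 5
Reactants: 8 2,4-dihydroxy-6-methoxy-3-(3-methylbut-2-en-1-yl)benzaldehyde
Product: 9 2-hydroxy-6-methoxy-3-(3-methylbut-2-en-1-yl)-4-[(triisopropylsilyl)oxy]benzaldehyde
Conditions: TIPSCl (1.05 equiv), imidazole (2.2 equiv), CH2Cl2, 0 °C
Reagents that add atoms: triisopropylsilyl chloride, CC(C)[Si](Cl)(C(C)C)C(C)C
Why: Selective O-silylation: the 4-OH para to the formyl group is the more acidic, non-chelated phenol, whereas the 2-OH is tied up in a hydrogen bond to the formyl oxygen, so one equivalent of silyl chloride should protect only the future O7.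

Step 6
Reactants: 9 2-hydroxy-6-methoxy-3-(3-methylbut-2-en-1-yl)-4-[(triisopropylsilyl)oxy]benzaldehyde
Product: 10 2-(hydroxymethyl)-3-methoxy-6-(3-methylbut-2-en-1-yl)-5-[(triisopropylsilyl)oxy]phenol
Conditions: NaBH4, THF/MeOH (4:1), 0 °C, short reaction time; pH 7 buffer work-up
Reagents that add atoms: none
Why: Borohydride reduction of the aldehyde gives the o-hydroxybenzyl alcohol; it is kept cold, worked up neutral and used at once because this electron-rich benzylic alcohol ionises easily.

Step 7
Reactants: 11 4-iodophenol; 12 vinylboronic acid pinacol ester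
Product: 13 4-[(E)-2-(4,4,5,5-tetramethyl-1,3,2-dioxaborolan-2-yl)ethenyl]phenol
Conditions: Pd(P(t-Bu)3)2 (5 mol %), i-Pr2NH (2 equiv), toluene, 80 °C
Reagents that add atoms: none
Why: Mizoroki–Heck arylation: after oxidative addition of the aryl iodide to zerovalent palladium, the vinylboronate reacts at its terminal C–H bond and keeps boron under anhydrous amine-base conditions (no hydroxide or alkoxide to trigger Suzuki transmetalation), and syn insertion/syn β-hydride elimination gives the E alkene.

Step 8
Reactants: 10 2-(hydroxymethyl)-3-methoxy-6-(3-methylbut-2-en-1-yl)-5-[(triisopropylsilyl)oxy]phenol; 13 4-[(E)-2-(4,4,5,5-tetramethyl-1,3,2-dioxaborolan-2-yl)ethenyl]phenol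
Product: 15 4-[(2S,3S)-5-methoxy-8-(3-methylbut-2-en-1-yl)-3-(4,4,5,5-tetramethyl-1,3,2-dioxaborolan-2-yl)-7-[(triisopropylsilyl)oxy]-3,4-dihydro-2H-chromen-2-yl]phenol (2,3-trans 3-boryl flavan), via o-quinone methide 14 (not isolated)
Conditions: 3,3′-bis(2,4,6-triisopropylphenyl)-1,1′-binaphthyl-2,2′-diyl hydrogen phosphate (10 mol %, the enantiomer that gives (2S,3S)-15), 13 (1.5 equiv), 5 Å MS, PhCF3, 0 °C; 10 added slowly by syringe pump
Reagents that add atoms: none
Why: Proposed new method: the phosphoric acid protonates the benzylic hydroxyl of 10 and, after loss of water, holds o-quinone methide 14 by a hydrogen bond to its carbonyl oxygen while its P=O accepts a hydrogen bond from the 4′-OH of 13; the boron-bearing carbon of 13 then attacks the methide CH2 (C3–C4), because the charge develops at the carbon stabilised by the 4-hydroxyphenyl group, and O1 closes on that carbon (O1–C2). The closest known reactions are chiral phosphoric acid-catalysed [4+2] additions of o-quinone methides generated in situ to hydroxystyrenes and thermal hetero-Diels–Alder additions of o-quinone methides to styrenes; an alkenylboronate as 2π partner of a methide unsubstituted at its terminus is the untested part. Ring C closes by an intermolecular, asynchronous inverse-demand oxa-[4+2] addition (in the stepwise limit a 6-exo-trig attack of the phenolate oxygen on the quinone-methide-like benzylic cation). C2 and C3 are set together: their trans relation follows from the E geometry of 13 under suprafacial addition, and their absolute configuration from the alkene face left open in the chiral phosphate pocket. The step needs C4-to-C(B) regiochemistry, retention of boron (no ipso-substitution or protodeboronation) and cross- over self-reaction of 14; the cation-stabilising hydroxyaryl group, the weakly Lewis-acidic pinacol ester with sieves to take up water, and slow addition of 10 with the bulky silyl ether shielding C6 should secure these.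

Step 9
Reactants: 15 2,3-trans 3-boryl flavan
Product: 16 (2R,3S)-2-(4-hydroxyphenyl)-5-methoxy-8-(3-methylbut-2-en-1-yl)-7-[(triisopropylsilyl)oxy]-3,4-dihydro-2H-chromen-3-ol
Conditions: NaBO3·4H2O (4 equiv), THF/H2O (1:1), rt
Reagents that add atoms: sodium perborate tetrahydrate, O[B-]1(O)OO[B-](O)(O)OO1.[Na+].[Na+]
Why: Perborate oxidation of the secondary alkyl pinacol boronate proceeds by 1,2-migration of C3 from boron to oxygen with retention, so the 3-OH should end trans to the aryl group, and the mild reagent leaves the prenyl alkene, the phenol and the silyl ether alone.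

Step 10
Reactants: 16 (2R,3S)-2-(4-hydroxyphenyl)-5-methoxy-8-(3-methylbut-2-en-1-yl)-7-[(triisopropylsilyl)oxy]-3,4-dihydro-2H-chromen-3-ol
Product: 17 8-prenylafzelechin 5-methyl ether
Conditions: Bu4NF (1.1 equiv), AcOH (1.1 equiv), THF, 0 °C
Reagents that add atoms: none
Why: Fluoride cleavage of the aryl silyl ether, buffered with acetic acid, frees the 7-OH without acid or strong base, so neither the prenyl group nor the configuration at the benzylic C2–O bond is put at risk.

**Compound list**

1 | 5-methoxyresorcinol (5-methoxybenzene-1,3-diol) | COc1cc(O)cc(O)c1 | starting material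
2 | 1-methoxy-3,5-bis(methoxymethoxy)benzene | COCOc1cc(OC)cc(OCOC)c1 | intermediate
3 | prenyl bromide (1-bromo-3-methylbut-2-ene) | CC(C)=CCBr | starting material
4 | [4-methoxy-2,6-bis(methoxymethoxy)phenyl]lithium, not isolated | [Li]c1c(OCOC)cc(OC)cc1OCOC | intermediate
5 | 5-methoxy-1,3-bis(methoxymethoxy)-2-(3-methylbut-2-en-1-yl)benzene | COCOc1cc(OC)cc(OCOC)c1CC=C(C)C | intermediate
6 | [6-methoxy-2,4-bis(methoxymethoxy)-3-(3-methylbut-2-en-1-yl)phenyl]lithium, not isolated | [Li]c1c(OC)cc(OCOC)c(CC=C(C)C)c1OCOC | intermediate
7 | 6-methoxy-2,4-bis(methoxymethoxy)-3-(3-methylbut-2-en-1-yl)benzaldehyde | O=Cc1c(OC)cc(OCOC)c(CC=C(C)C)c1OCOC | intermediate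
8 | 2,4-dihydroxy-6-methoxy-3-(3-methylbut-2-en-1-yl)benzaldehyde | O=Cc1c(OC)cc(O)c(CC=C(C)C)c1O | intermediate
9 | 2-hydroxy-6-methoxy-3-(3-methylbut-2-en-1-yl)-4-[(triisopropylsilyl)oxy]benzaldehyde | O=Cc1c(OC)cc(O[Si](C(C)C)(C(C)C)C(C)C)c(CC=C(C)C)c1O | intermediate
10 | 2-(hydroxymethyl)-3-methoxy-6-(3-methylbut-2-en-1-yl)-5-[(triisopropylsilyl)oxy]phenol | COc1cc(O[Si](C(C)C)(C(C)C)C(C)C)c(CC=C(C)C)c(O)c1CO | intermediate
11 | 4-iodophenol | Oc1ccc(I)cc1 | starting material
12 | vinylboronic acid pinacol ester (2-ethenyl-4,4,5,5-tetramethyl-1,3,2-dioxaborolane) | C=CB1OC(C)(C)C(C)(C)O1 | starting material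
13 | 4-[(E)-2-(4,4,5,5-tetramethyl-1,3,2-dioxaborolan-2-yl)ethenyl]phenol | Oc1ccc(/C=C/B2OC(C)(C)C(C)(C)O2)cc1 | intermediate
14 | 5-methoxy-6-methylidene-2-(3-methylbut-2-en-1-yl)-3-[(triisopropylsilyl)oxy]cyclohexa-2,4-dien-1-one (o-quinone methide), not isolated | C=C1C(OC)=CC(O[Si](C(C)C)(C(C)C)C(C)C)=C(CC=C(C)C)C1=O | intermediate
15 | 4-[(2S,3S)-5-methoxy-8-(3-methylbut-2-en-1-yl)-3-(4,4,5,5-tetramethyl-1,3,2-dioxaborolan-2-yl)-7-[(triisopropylsilyl)oxy]-3,4-dihydro-2H-chromen-2-yl]phenol; aryl and boron trans, same spatial arrangement as in 17 (the descriptors differ only because boron ranks below carbon) | COc1cc(O[Si](C(C)C)(C(C)C)C(C)C)c(CC=C(C)C)c2c1C[C@H](B1OC(C)(C)C(C)(C)O1)[C@@H](c1ccc(O)cc1)O2 | intermediate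
16 | (2R,3S)-2-(4-hydroxyphenyl)-5-methoxy-8-(3-methylbut-2-en-1-yl)-7-[(triisopropylsilyl)oxy]-3,4-dihydro-2H-chromen-3-ol | COc1cc(O[Si](C(C)C)(C(C)C)C(C)C)c(CC=C(C)C)c2c1C[C@H](O)[C@@H](c1ccc(O)cc1)O2 | intermediate
17 | 8-prenylafzelechin 5-methyl ether, (2R,3S)-2-(4-hydroxyphenyl)-5-methoxy-8-(3-methylbut-2-en-1-yl)-3,4-dihydro-2H-chromene-3,7-diol | COc1cc(O)c(CC=C(C)C)c2c1C[C@H](O)[C@@H](c1ccc(O)cc1)O2 | target

**Count**

Total steps: 10. Longest linear sequence: 9 steps (steps 1–6, 8, 9, 10); step 7 is the side branch.

**Steps most likely to fail**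

Step 8. What may go wrong:
- loss of boron by ipso-substitution or protodeboronation once the C3–C4 bond has formed;
- self-condensation of the methide with the electron-rich ring of a second molecule;
- poor facial discrimination, because the only anchoring point on the alkene partner is the remote 4′-OH.

The fallback leaves 10 aside, sets out from aldehyde 9 and boronate 13, and uses known reactions only. Boronate 13 is exchanged with methylboronic acid (acetone/0.1 M HCl, rt) to give (E)-[2-(4-hydroxyphenyl)ethenyl]boronic acid F1. Heating 9 and F1 with catalytic dibenzylamine (dioxane, 90 °C; Petasis-type alkenyl transfer to the iminium ion, loss of the amine, 6π-oxa-electrocyclisation) should give racemic 4-[5-methoxy-8-(3-methylbut-2-en-1-yl)-7-[(triisopropylsilyl)oxy]-2H-chromen-2-yl]phenol F2. Copper-catalysed protoboration of its styrenic C3=C4 bond (CuCl, a chiral bisphosphine such as Ph-BPE in the enantiomeric form that consumes the (S)-chromene, NaOt-Bu, B2pin2, MeOH, THF, 0 °C) is then run to about half conversion as a kinetic resolution. Copper and boron add syn, on the face away from the C2 aryl group, with boron at C3, and protonolysis of the benzylic C4–Cu bond gives 15, where the fallback rejoins the route. The prenyl alkene is not activated for borylcupration. The price is that at most half of F2 can be used; the slow-reacting enantiomer is recovered.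

Step 4. What may go wrong: acid-promoted addition of a neighbouring phenol to the prenyl double bond (closure to a 2,2-dimethylchroman) or hydration of the alkene while the second MOM group is being removed.

The fallback keeps the side chain as an allyl group during the acid step and builds the prenyl group afterwards. It sets out from 2 through its lithio derivative 4 (as in step 2), which is quenched with allyl bromide (CuI cat., THF) to give 5-methoxy-1,3-bis(methoxymethoxy)-2-(prop-2-en-1-yl)benzene F3. HCl/MeOH removes both MOM groups to give 5-methoxy-2-(prop-2-en-1-yl)benzene-1,3-diol F4. Vilsmeier–Haack formylation (POCl3, DMF, MeCN, 0 °C → rt, then aqueous hydrolysis) at one of the two equivalent free positions gives 2,4-dihydroxy-6-methoxy-3-(prop-2-en-1-yl)benzaldehyde F5. Cross-metathesis with 2-methyl-2-butene (second-generation Grubbs catalyst, CH2Cl2, 40 °C) converts allyl into prenyl and comes back to the route at 8.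

Step 7. What may go wrong: Suzuki-type transmetalation of the boronate once the phenol is deprotonated (loss of boron, styrene and stilbene formation) or a second arylation of the product.

The fallback sets out from 12 and commercial 4-acetoxystyrene. Cross-metathesis (second-generation Grubbs catalyst, CH2Cl2, 40 °C; E-selective, ethene lost) gives 4-[(E)-2-(4,4,5,5-tetramethyl-1,3,2-dioxaborolan-2-yl)ethenyl]phenyl acetate F6. Methanolysis of the aryl acetate (K2CO3, MeOH, 0 °C) comes back to the route at 13.

**Further compounds**

F1 | step 8 | (E)-[2-(4-hydroxyphenyl)ethenyl]boronic acid | Oc1ccc(/C=C/B(O)O)cc1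
F2 | step 8 | rac-4-[5-methoxy-8-(3-methylbut-2-en-1-yl)-7-[(triisopropylsilyl)oxy]-2H-chromen-2-yl]phenol (racemate) | COc1cc(O[Si](C(C)C)(C(C)C)C(C)C)c(CC=C(C)C)c2c1C=CC(c1ccc(O)cc1)O2
F3 | step 4 | 5-methoxy-1,3-bis(methoxymethoxy)-2-(prop-2-en-1-yl)benzene | COCOc1cc(OC)cc(OCOC)c1CC=C
F4 | step 4 | 5-methoxy-2-(prop-2-en-1-yl)benzene-1,3-diol | COc1cc(O)c(CC=C)c(O)c1
F5 | step 4 | 2,4-dihydroxy-6-methoxy-3-(prop-2-en-1-yl)benzaldehyde | O=Cc1c(OC)cc(O)c(CC=C)c1O
F6 | step 7 | 4-[(E)-2-(4,4,5,5-tetramethyl-1,3,2-dioxaborolan-2-yl)ethenyl]phenyl acetate | CC(=O)Oc1ccc(/C=C/B2OC(C)(C)C(C)(C)O2)cc1
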